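A straight line in time and a first-order decay of L, each drawn through the last dusk reading, lie closer together inside the dusk run than they do at the end of south, so the dispute is worth having before the flasks are run.

in all of them: L 0.050 M
- dusk: D 28 µM; Q 10 µM; run made earlier
- south: D 42 µM; Q 10 µM; time 2.5 d
- west: D 42 µM; Q 20 µM; time 2.5 d
- south-west: D 42 µM; Q 40 µM; time 2.5 d

dusk run (percent of the L charged): time / h: Z / % = 1.50: 2.0; 3.00: 4.6; 5.00: 6.3; 8.00: 9.4; 12.0: 13.6; 20.0: 22.7

(readings scatter by 0.5 percentage points)

- "hardly changes" means that all values lie within two and a half points (for a concentration: within two and a half percent of the largest)
- no earlier run changes the charge of D; that part of a forecast is a guess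
- no earlier run changes the charge of Q; that part of a forecast is a guess

- amount of Z at the end, in percent of the L charged for south, west, south-west, in this order
- the shape of the row from first to last (falls, then rises / rises, then falls / hardly changes / falls all the way / rises all the way)

The forecast holds the line. It reads the dusk run as “near zero order in L, with D saturated”, scales the slope of 1.14 % per hour with the charge of D, and gives 97%, 97% and 95%, a row that "hardly changes".

I hold the decay, and my reckoning differs from the forecast's. I freeze the working catalyst at its charge, which makes L pseudo-first-order, and carry one quantity: κ, the first-order constant of L per unit of [D] charged, here 460 /M/h, taken from 22.7% of Z at 20.0 h in the dusk run.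

At 12.0 h κ gives 14.3% of Z, while the line gives 13.6% and the reading is 13.6%. The gap of 0.70 percentage points is less than two standard deviations, so this reading does not choose between us.

We both scale with [D], which is a guess. Since [Q] is 10 µM in dusk and in south, κ passes to south unchanged and gives 68.6%, lower than the forecast's figure. For west and south-west I name no figure, because no earlier run changes [Q].

The simulation gives 75.4%, 73.1% and 68.7%, and the row falls all the way.

    L + D → X (k = 15.7 /M/min)
    X → G (k = 2.71 /min)
    G → D + Z (k = 0.952 /min)
    D + Q ⇌ E, settled at all times (K = 12000 /M)

South stands 22 points below the forecast and 6.8 points above κ's figure, so the decay wins, and the line keeps the dusk stretch up to 22.7% of Z. In south the turnover of L + D → X up to the end was half done at 0.989 d, while L fell to 54.0% by 1.25 d and 25% by the end, and κ averaged over that run is 557 /M/h. In south-west, where E held 21.6% of the catalyst charged at the end against 6.43% in south, κ averaged over the run is 461 /M/h, a ratio of 0.828 to south's, and the catalyst outside E at the end stood in a ratio of 0.838.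

Readings and results were computed on assumed constants; scatter was added.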